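## The problem

The target (40; atoms are numbered in the order in which they stand in its SMILES string) is a trans,trans-fused 6-5-6 carbotricycle: ring A (C7, C8, C9, C11, C12, C14), ring B (C6, C7, C14, C15, C34) and ring C (C3, C4, C5, C6, C34, C33). Its C15 oxygen and its C33 acyl carbon C31 are bridged by a bent 13-membered para-cyclophane that contains a 5-hydroxypyrrolidin-2-one (C24, C26, C27, C28, N30). Nine of the eleven stereocenters sit on the tricycle. Ring A carries all four substituents equatorially, so it can be built first and then fixes the trans A/B fusion; C6 can steer C34, and the finished ring B can steer C33 and C3. C27 (between two carbonyls) and the hemiaminal carbon C24 are exchangeable and should be left to equilibrate at the end. The awkward center is C15: its aryloxy group is cis to the C33 arm and peri to the equatorial C12 methyl, the more hindered of the two positions. The hemiaminal, the enolizable β-keto amide, the doubly allylic C3–H and the two alkenes C1=C2 and C4=C5 rule out late hydrogenation, ozonolysis and strong acid, and the cyclophane is strained. The enabling feature is on ring B: C15 bears oxygen and its neighbour C34 bears the C33 arm that leads to the C31 carbonyl. That is the pattern left by addition of a ketyl to the β-carbon of an enoate, and the anti hydroxy ester that this reaction normally gives is one inversion away from the target ether.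

## Retrosynthesis

Lactam (C28–N30, N30–C24). The hydroxy lactam of 40 is the closed form of a primary β-keto amide with a C24 ketone, so both C–N bonds are cut first to give the macrocyclic diketo ester 39. This removes the two exchangeable stereocenters and the most fragile group in one move, in preference to carrying a hemiaminal through a ring closure. The forward reaction must aminolyse the ester and let C24 and C27 settle.

Macrocycle (C26–C27). Of the ring bonds, C26–C27 is the one that lies between a doubly activated carbon and a ketone α-carbon. Cutting it gives chloroketone 38 and needs no oxidation-state change after closure, unlike a cut at C23/C24 through an alkene or at C15–O with retention. The forward reaction is an irreversible intramolecular C-alkylation of a β-keto ester enolate that has to pay for the cyclophane strain.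

Ansa arm (C27–C31, side-chain oxidation level). 38 comes from acid 34 by two-carbon homologation (36) and unmasking of a silyl-protected chlorohydrin (37). The three side-chain carbons C23, C24 and C26 are already on the aryl ring, so no late C–C bond has to be made at the arene.

Ring C (C4=C5, then C33–C3). Cutting the ring alkene of 34 gives triene acid 33, and cutting C33–C3 by a [3,3] shift gives pentadienyl ester 30, made from acid 27 and dienol 29 (from acid 28). This pair of cuts is preferred to an alkylation at C33 because C3 needs no stereocontrol before ring closure (it carries two identical vinyl groups) and C33 is set next to the finished ring B. The forward reactions must select the C33 face and one of the two vinyl groups.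

Aryl ether (C15–O). 27 comes from ester 26, and 26 from hydrindanol 17 and phenol 25 by substitution with inversion. This is chosen over arylation with retention because the alcohol that the ring B closure delivers is the C15 epimer. 25 is a three-step fragment from 1,4-diiodobenzene 18 and (S)-epichlorohydrin 19 via 21 and 22.

Ring B (C15–C34). This is the key cut. It opens 17 to aldehyde enoate 16, which has one ring and two stereocenters fewer. It is preferred to cuts at C6–C34 or C14–C15 because both ends are simple carbonyl functions, and because the trans-diequatorial C7–C14 bond of ring A and the C6 substituent are placed to direct the closure. The forward reaction must close five-membered ring B trans-fused, put the C33 arm trans to the C6 vinyl group and the hydroxyl anti to the arm.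

C6 and its two arms. The enoate of 16 comes from lactol 13 by Wittig olefination (14), the vinyl group by sulfoxide elimination (15), and the aldehyde by oxidation. The C6 stereocenter is traced back to trans-fused δ-lactone 12, made from 11, where C6 is α to the carbonyl of a rigid bicycle and its substituent takes the equatorial position. This makes the C6 configuration a thermodynamic outcome rather than a matter of acyclic induction from C7.

Ring A. Lactone 11 comes from all-equatorial ester 8 (via 9 and 10), and 8 from the cis series 7, 6 and 5 by one-carbon homologation and epimerization at C14. Cutting C7–C8 and C12–C14 of 4/3 leads to butenolide 1 and diene 2, both commercially available. A cis dienophile is chosen because it puts C12, C14 and C7 on one face; this lets a single hydrogenation set C9 and leaves only C14 to be inverted.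

## Roads not taken

Alternative 1: Rings A and B are cut together at C7–C14 and C11–C12. In the forward step EtAlCl2 would promote the intramolecular Diels–Alder reaction of tetraene A1, a preformed ring C carrying a methylbutadienyl group on C6 and a tethered (E)-enoate, to tricycle A2. Its merit is large: two rings and the C7, C14 and C12 stereocenters form in one step, trans-hydrindanes are the normal result for terminally activated trienes of this length, and the route is convergent. For this target the weak points come afterwards. C12 arrives as a methoxycarbonyl group and needs three steps to become methyl. The new C8=C9 alkene must then be hydrogenated to set C9 while C1=C2 and C4=C5 survive, although it is the most substituted and least reactive of the three. Ring C with four contiguous stereocenters has to be made enantiopure before the key step. In bonds and rings per step Alternative 1 is better than the chosen plan. The chosen plan sets against this that both methyl groups are in place from the second step, when the only alkene in the molecule is the one being hydrogenated, and that no alkene has to be differentiated later.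

Alternative 2: The macrocycle is cut at C23–C24 through an alkene. In the forward step t-BuOK would convert the 14-membered α-chloro sulfone A3 into an episulfone that loses SO2 and gives the 13-membered (Z)-styrene A4. Its merit is that the ring is closed at an unstrained size and the strain is paid for by extrusion of SO2; for a bent para-cyclophane this is the safer way to the macrocycle, and that must be conceded. Its weak points are its length (thioether, sulfone, chlorination, then epoxidation, reductive opening and oxidation to reach the C24 ketone). The β-keto ester is the most acidic site of A3. Above all, the C23=C24 alkene of A4 has to be oxidized in the presence of C1=C2 and C4=C5. The chosen plan closes the ring directly with C24 already a ketone and so saves about five steps and the alkene differentiation; it carries the risk of a direct 13-membered closure in exchange. Alternative 2 also says nothing about how the tricycle is made.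

Alternative 3: Ring C is cut at C4=C5. In the forward step the second-generation Grubbs catalyst would join the C6 vinyl group of triene A5 to one of the two vinyl groups on C3 and give tricyclic ester A6, making C3 a stereocenter. The reaction is mild, releases only ethylene and needs no stereocontrol at C3 beforehand. For ring C it is as good as anything available, and the chosen plan uses the same closure as its step 22. As the centre of a strategy it is weaker: it presupposes rings A and B with six stereocenters and the C15 ether, and so leaves the hydrindane unanswered. The choice between the two vinyl groups is also kinetic and cannot be corrected afterwards, because the pendant vinyl group of the product cannot re-enter productive metathesis. The chosen key step forms only one ring, but it fixes the ring B stereocenters that later direct both C33 and this vinyl selection.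

Key step: step 13

Assumption: the C24 and C27 configurations of 40 are taken to be those favoured at equilibrium in the macrocycle (C27 is enolizable and the C24 hemiaminal opens and closes), so the last step is run under equilibrating conditions.

## Steps

Step 1
Reactants: 1 (5R)-5-[(1R,2S,5R)-menthyloxy]furan-2(5H)-one; 2 (E)-2-methylpenta-1,3-diene
Product: 3 cis-fused Diels–Alder lactone acetal (C12 methyl and the C14–C15 and C7–C6 bonds on one face; menthyloxy group trans to C8)
Conditions: 2 (3 equiv), BHT (cat.), PhMe, sealed tube, 110 °C
Reagents that add atoms: none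
Why: Thermal Diels–Alder reaction of a 5-alkoxybutenolide; the diene adds anti to the menthyloxy group (absolute configuration of C7 and C14), endo to the lactone carbonyl (C12 methyl cis to the lactone) and with its CH2 terminus on the β-carbon, as both methyl groups of 2 direct.

Step 2
Reactants: 3 Diels–Alder adduct
Product: 4 saturated lactone acetal (C9 methyl cis to C12 methyl)
Conditions: H2 (1 atm), Pd/C, EtOAc, rt
Reagents that add atoms: none
Why: Heterogeneous hydrogenation of the only alkene; hydrogen is delivered to the convex face, opposite the lactone ring and the C12 methyl, which places the C9 methyl cis to the C12 methyl.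

Step 3
Reactants: 4 saturated lactone acetal
Product: 5 hydroxy lactone (3-hydroxy-5,7-dimethylhexahydroisobenzofuran-1(3H)-one; both anomers; closed form of the cis formyl acid)
Conditions: 2 M HCl, 1,4-dioxane, 80 °C
Reagents that add atoms: water, O
Why: Acid hydrolysis of the mixed acetal frees the aldehyde oxidation level at C6 and releases menthol for reuse; no ring A stereocenter is touched.

Step 4
Reactants: 5 hydroxy lactone
Product: 6 cis-2-(2-methoxyvinyl)-4,6-dimethylcyclohexane-1-carboxylic acid (E/Z mixture; carboxyl axial)
Conditions: Ph3P(CH2OMe)Cl (3.5 equiv), KHMDS (3.3 equiv), THF, 0 °C → rt; NaH2PO4 work-up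
Reagents that add atoms: (methoxymethyl)triphenylphosphonium chloride, [Cl-].COC[P+](c1ccccc1)(c1ccccc1)c1ccccc1
Why: Wittig methoxymethylenation; the first equivalent of ylide opens the lactol to the carboxylate aldehyde, which is olefinated, so that C34 is added as a masked aldehyde and C7 (equatorial) is not disturbed.

Step 5
Reactants: 6 cis enol ether acid
Product: 8 methyl ester with all four ring A substituents equatorial, via cis methyl ester 7 (not isolated)
Conditions: MeI, K2CO3, DMF, rt; then NaOMe (0.3 equiv), MeOH, 65 °C
Reagents that add atoms: iodomethane, CI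
Why: Carboxylate alkylation followed by base epimerization of the only enolizable center, C14, from the axial to the equatorial ester (thermodynamic control); this sets the trans C7/C14 relationship, and the minor cis ester can be recycled.

Step 6
Reactants: 8 all-equatorial methyl ester
Product: 9 [2-(2-methoxyvinyl)-4,6-dimethylcyclohexyl]methanol (all-equatorial)
Conditions: LiAlH4, THF, 0 °C
Reagents that add atoms: none
Why: Hydride reduction of the ester to the C15 primary alcohol; the enol ether is inert and C14 is no longer epimerizable.

Step 7
Reactants: 9 hydroxy enol ether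
Product: 11 trans-fused δ-lactone (6,8-dimethylhexahydro-1H-isochromen-3(4H)-one), via cyclic methyl acetal 10 (not isolated)
Conditions: PPTS (cat.), CH2Cl2, rt; then mCPBA, BF3·OEt2 (cat.), 0 °C
Reagents that add atoms: mCPBA (3-chloroperoxybenzoic acid), OOC(=O)c1cccc(Cl)c1
Why: Acid-catalysed addition of the hydroxyl to the enol ether gives the six-membered mixed acetal, which the peracid and Lewis acid oxidize to the lactone (oxidation of a lactol ether); no alkene is present at this stage.

Step 8
Reactants: 11 trans-fused δ-lactone
Product: 12 lactone with a 2-(phenylsulfinyl)ethyl group equatorial on C6 (trans to C8; both sulfur epimers)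
Conditions: LDA, THF, −78 °C; PhS(O)CH=CH2, −78 → −30 °C; NH4Cl; then t-BuOK (0.2 equiv), t-BuOH–THF, 0 °C
Reagents that add atoms: phenyl vinyl sulfoxide, C=CS(=O)c1ccccc1
Why: Michael addition of the lactone enolate to an aryl vinyl sulfoxide (vinyl cation equivalent); C6 is α to the carbonyl of a rigid trans-fused bicycle, so brief base equilibration leaves the new chain equatorial, trans to C8, which is the target configuration.

Step 9
Reactants: 12 sulfinylethyl lactone
Product: 13 lactol (both anomers)
Conditions: DIBAL-H (2.2 equiv), CH2Cl2, −78 °C
Reagents that add atoms: none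
Why: Partial reduction of a lactone to the lactol at low temperature; the sulfoxide is not reduced under these conditions.

Step 10
Reactants: 13 lactol
Product: 14 methyl (E)-4-[2-(hydroxymethyl)-3,5-dimethylcyclohexyl]-6-(phenylsulfinyl)hex-2-enoate
Conditions: Ph3P=CHCO2Me, PhCO2H (cat.), THF, 50 °C
Reagents that add atoms: methyl (triphenylphosphoranylidene)acetate, COC(=O)C=P(c1ccccc1)(c1ccccc1)c1ccccc1
Why: Wittig olefination of the open hydroxy aldehyde with a stabilized ylide gives the (E)-enoate (C34=C33–C31) and frees the C15 hydroxyl; the vinyl group is still masked, so C6 is an ordinary α-branched aldehyde carbon and neither epimerizes nor moves into conjugation.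

Step 11
Reactants: 14 hydroxy enoate sulfoxide
Product: 15 methyl (E)-4-[2-(hydroxymethyl)-3,5-dimethylcyclohexyl]hexa-2,5-dienoate
Conditions: CaCO3, PhMe, 110 °C
Reagents that add atoms: none
Why: Thermal syn-elimination of the sulfoxide (sulfoxide pyrolysis) can only give the terminal C5=C4 vinyl group; the neutral medium leaves the doubly allylic C6–H and the free hydroxyl alone.

Step 12
Reactants: 15 hydroxy dienoate
Product: 16 methyl (E)-4-(2-formyl-3,5-dimethylcyclohexyl)hexa-2,5-dienoate
Conditions: DMP, NaHCO3, CH2Cl2, 0 °C → rt
Reagents that add atoms: none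
Why: Dess–Martin oxidation of the primary alcohol under buffered conditions; the C15 aldehyde is equatorial, so its α-carbon C14 is already in the stable configuration.

Step 13
Reactants: 16 aldehyde enoate
Product: 17 methyl 2-[1-hydroxy-5,7-dimethyl-3-vinyl-octahydro-1H-inden-2-yl]acetate (trans-fused; hydroxyl anti to the acetate arm; arm trans to the vinyl group)
Conditions: SmI2 (2.5 equiv), MeOH (4 equiv), THF, −78 °C
Reagents that add atoms: none
Why: SmI2 (divalent samarium) transfers one electron to the C15 aldehyde, the samarium ketyl adds to the enoate β-carbon C34, and the α-ester radical is reduced by a second equivalent to a trivalent samarium enolate that methanol protonates. The closest known reaction type is the SmI2-mediated ketyl–olefin cyclization of aldehydes onto α,β-unsaturated esters, which gives anti 2-(alkoxycarbonylmethyl)cyclopentanols. Ring B closes in the 5-exo-trig mode through a chair-like transition state fused to ring A at the trans-diequatorial C7–C14 bond, so the hydrindane is trans-fused. C34 is controlled by C6: the vinyl group takes the pseudo-equatorial position, which places the new C34–C33 arm trans to it. C15 is controlled by the oxygen–samarium bond, which takes the pseudo-axial position; there it is anti to the enoate and avoids the equatorial C12 methyl, which is peri to the pseudo-equatorial site, so both effects put the hydroxyl anti to the arm. The step needs cyclization to outrun simple reduction or pinacol coupling, which the activated (E)-enoate five atoms away and the low temperature should secure. It also needs anti over syn selectivity; the anti product cannot lactonize and is the C15 epimer that the inverting etherification requires.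

Step 14
Reactants: 18 1,4-diiodobenzene; 19 (S)-epichlorohydrin
Product: 21 (S)-1-chloro-3-(4-iodophenyl)propan-2-ol, via 4-iodophenylmagnesium chloride 20 (not isolated)
Conditions: i-PrMgCl·LiCl (1.0 equiv), THF, −20 °C; then CuI (10 mol %), 19, −20 → 0 °C
Reagents that add atoms: isopropylmagnesium chloride–lithium chloride, CC(C)[Mg]Cl.[Li+].[Cl-] (magnesium and chlorine stay in 20 only)
Why: Iodine–magnesium exchange stops after one iodine because the aryl Grignard is electron-rich, and the copper-catalysed opening of the epoxide at its CH2 terminus gives the chlorohydrin with the stereocenter untouched (this center is removed later).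

Step 15
Reactants: 21 chlorohydrin
Product: 22 (S)-tert-butyl{[1-chloro-3-(4-iodophenyl)propan-2-yl]oxy}dimethylsilane
Conditions: TBSCl, imidazole, DMF, rt
Reagents that add atoms: tert-butyldimethylsilyl chloride, C[Si](C)(Cl)C(C)(C)C
Why: Standard silylation of a secondary alcohol; the silyl ether masks the future C24 ketone through the basic steps to come.

Step 16
Reactants: 22 aryl iodide
Product: 25 4-[(S)-2-(tert-butyldimethylsilyloxy)-3-chloropropyl]phenol, via arylmagnesium chloride 23 (not isolated), via dimethyl arylboronate 24 (not isolated)
Conditions: i-PrMgCl·LiCl, THF, 0 °C; B(OMe)3, −78 °C → rt; then H2O2, aq. NaOH, 0 °C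
Reagents that add atoms: isopropylmagnesium chloride–lithium chloride, CC(C)[Mg]Cl.[Li+].[Cl-] (magnesium and chlorine stay in 23 only); trimethyl borate, COB(OC)OC (boron and methoxy groups stay in 24 only); hydrogen peroxide, OO
Why: Iodine–magnesium exchange, borylation and oxidative carbon-to-oxygen migration convert the aryl iodide into the phenol; the primary chloride and the silyl ether tolerate the cold, brief basic oxidation.

Step 17
Reactants: 17 hydrindanol ester; 25 phenol
Product: 26 aryl ether methyl ester (aryloxy group on C15 cis to the acetate arm)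
Conditions: PPh3, DIAD, PhMe, 0 → 60 °C
Reagents that add atoms: none
Why: Mitsunobu etherification; the phenoxide displaces the pseudo-axial oxyphosphonium group with inversion and so gives the natural C15 configuration, which the anti alcohol of step 13 was made for.

Step 18
Reactants: 26 aryl ether methyl ester
Product: 27 aryl ether carboxylic acid
Conditions: LiOH, THF–MeOH–H2O, rt; then aq. HCl to pH 3
Reagents that add atoms: lithium hydroxide, [Li+].[OH-]
Why: Saponification of the unhindered methyl ester; the silyl ether and the β-branched primary chloride are stable at room temperature.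

Step 19
Reactants: 28 (E)-penta-2,4-dienoic acid
Product: 29 (E)-penta-2,4-dien-1-ol
Conditions: LiAlH4, Et2O, 0 °C
Reagents that add atoms: none
Why: 1,2-Reduction of the dienoic acid to the dienol; the (E)-alkene is kept.

Step 20
Reactants: 27 carboxylic acid; 29 dienol
Product: 30 (E)-penta-2,4-dienyl ester
Conditions: EDC·HCl, DMAP, CH2Cl2, 0 °C → rt
Reagents that add atoms: none
Why: Carbodiimide (Steglich) esterification under neutral conditions sets up the allyl ester for the rearrangement.

Step 21
Reactants: 30 pentadienyl ester
Product: 33 carboxylic acid with a penta-1,4-dien-3-yl group on C33, via silyl ketene acetal 31 (not isolated), via trimethylsilyl ester 32 (not isolated)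
Conditions: KHMDS, TMSCl–Et3N, THF, −78 → 45 °C; aq. HCl
Reagents that add atoms: chlorotrimethylsilane, C[Si](C)(C)Cl (silyl group stays in 31 and 32 only)
Why: Ireland–Claisen rearrangement forms C33–C3; with C34–H in the plane of the ketene acetal (allylic strain) the allyl unit reaches C33 from the face next to C6–H and not from the face screened by the cis aryloxy group on C15, which gives the target C33 configuration, while C3 carries two vinyl groups and is not yet stereogenic.

Step 22
Reactants: 33 triene acid
Product: 34 tricyclic acid (ring C closed; C3 vinyl trans to the C33 carboxyl)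
Conditions: second-generation Grubbs catalyst (5 mol %), CH2Cl2 (5 mM), 40 °C
Reagents that add atoms: none
Why: Ring-closing metathesis between the C6 vinyl group and one of the two vinyl groups on C3 forms C4=C5; the vinyl group that lets the other stay pseudo-equatorial on the forming cyclohexene, trans to the C33 carboxyl, is expected to react, which sets C3.

Step 23
Reactants: 34 tricyclic acid
Product: 36 β-keto methyl ester, via acyl imidazolide 35 (not isolated)
Conditions: CDI, THF, rt; then KO2CCH2CO2Me, MgCl2, Et3N, MeCN, 45 °C; aq. HCl
Reagents that add atoms: potassium methyl malonate, [K+].[O-]C(=O)CC(=O)OC; 1,1'-carbonyldiimidazole, O=C(n1ccnc1)n1ccnc1 (imidazolyl group stays in 35 only)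
Why: Masamune decarboxylative Claisen condensation of the magnesium malonate with the acyl imidazolide adds C27 and C28; C33, if it enolizes, returns to its equatorial, natural configuration.

Step 24
Reactants: 36 β-keto ester silyl ether
Product: 37 β-keto ester chlorohydrin
Conditions: HF·pyridine, THF–pyridine, 0 °C → rt
Reagents that add atoms: none
Why: Buffered fluoride desilylation; acidic conditions keep the chlorohydrin from closing to an epoxide and leave the β-keto ester and the aryl ether alone.

Step 25
Reactants: 37 chlorohydrin
Product: 38 chloromethyl ketone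
Conditions: DMP, NaHCO3, CH2Cl2, 0 °C
Reagents that add atoms: none
Why: Dess–Martin oxidation of the secondary alcohol gives the α-chloro ketone (C24) without touching the alkenes or the β-keto ester.

Step 26
Reactants: 38 chloromethyl ketone
Product: 39 macrocyclic 1,4-diketone methyl ester (13-membered para-cyclophane)
Conditions: Cs2CO3, MeCN (1 mM, slow addition), 50 °C
Reagents that add atoms: none
Why: Intramolecular C-alkylation of the β-keto ester enolate (C27) by the α-chloro ketone (C26) under high dilution; the substitution is fast and irreversible, and closure through C27 gives the 1,4-diketone directly.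

Step 27
Reactants: 39 macrocyclic diketo ester
Product: 40 target
Conditions: NH3 (7 M in MeOH)–H2O, sealed tube, 110 °C
Reagents that add atoms: ammonia, N
Why: Aminolysis of the β-keto ester gives the primary amide, whose nitrogen adds to the C24 ketone (hemiaminal formation); C27 epimerizes through the enol and C24 through ring opening, so the benzyl and acyl arms end cis on the lactam as the macrocycle requires.

## Compound list

1 | (5R)-5-[(1R,2S,5R)-menthyloxy]furan-2(5H)-one | O=C1C=C[C@H](O[C@@H]2C[C@H](C)CC[C@H]2C(C)C)O1 | starting material
2 | (E)-2-methylpenta-1,3-diene | C=C(C)/C=C/C | starting material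
3 | cis-fused 3-(menthyloxy)-5,7-dimethyl-3a,4,7,7a-tetrahydroisobenzofuran-1(3H)-one; C12 methyl, C14–C15 and C7–C6 bonds on one face, menthyloxy trans to C8 | O=C1O[C@@H](O[C@@H]3C[C@H](C)CC[C@H]3C(C)C)[C@@H]2CC(C)=C[C@H](C)[C@H]12 | intermediate
4 | hexahydro analogue of 3; C9 methyl cis to C12 methyl | O=C1O[C@@H](O[C@@H]3C[C@H](C)CC[C@H]3C(C)C)[C@@H]2C[C@H](C)C[C@H](C)[C@H]12 | intermediate
5 | cis-fused 3-hydroxy-5,7-dimethylhexahydroisobenzofuran-1(3H)-one (both anomers) | O=C1OC(O)[C@@H]2C[C@H](C)C[C@H](C)[C@H]12 | intermediate
6 | cis-2-(2-methoxyvinyl)-4,6-dimethylcyclohexane-1-carboxylic acid (E/Z mixture; carboxyl axial) | COC=C[C@@H]1C[C@H](C)C[C@H](C)[C@@H]1C(=O)O | intermediate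
7 | methyl ester of 6 (cis) | COC=C[C@@H]1C[C@H](C)C[C@H](C)[C@@H]1C(=O)OC | intermediate
8 | methyl 2-(2-methoxyvinyl)-4,6-dimethylcyclohexane-1-carboxylate, all substituents equatorial (C14 epimer of 7) | COC=C[C@@H]1C[C@H](C)C[C@H](C)[C@H]1C(=O)OC | intermediate
9 | [2-(2-methoxyvinyl)-4,6-dimethylcyclohexyl]methanol, all-equatorial | COC=C[C@@H]1C[C@H](C)C[C@H](C)[C@H]1CO | intermediate
10 | trans-fused 3-methoxy-6,8-dimethyloctahydro-1H-isochromene (both anomers) | COC1C[C@@H]2C[C@H](C)C[C@H](C)[C@H]2CO1 | intermediate
11 | trans-fused 6,8-dimethylhexahydro-1H-isochromen-3(4H)-one | O=C1C[C@@H]2C[C@H](C)C[C@H](C)[C@H]2CO1 | intermediate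
12 | 11 with a 2-(phenylsulfinyl)ethyl group equatorial on C6 (position 4 of the isochromanone; trans to C8; both sulfur epimers) | O=C1[C@@H](CCS(=O)c3ccccc3)[C@@H]2C[C@H](C)C[C@H](C)[C@H]2CO1 | intermediate
13 | lactol of 12 (both anomers) | OC1[C@@H](CCS(=O)c3ccccc3)[C@@H]2C[C@H](C)C[C@H](C)[C@H]2CO1 | intermediate
14 | methyl (E)-4-[2-(hydroxymethyl)-3,5-dimethylcyclohexyl]-6-(phenylsulfinyl)hex-2-enoate | O=S(CC[C@H](/C=C/C(=O)OC)[C@@H]1C[C@H](C)C[C@H](C)[C@H]1CO)c1ccccc1 | intermediate
15 | methyl (E)-4-[2-(hydroxymethyl)-3,5-dimethylcyclohexyl]hexa-2,5-dienoate | C=C[C@H](/C=C/C(=O)OC)[C@@H]1C[C@H](C)C[C@H](C)[C@H]1CO | intermediate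
16 | methyl (E)-4-(2-formyl-3,5-dimethylcyclohexyl)hexa-2,5-dienoate (ring A aldehyde with vinyl and enoate arms on C6) | C=C[C@H](/C=C/C(=O)OC)[C@@H]1C[C@H](C)C[C@H](C)[C@H]1C=O | intermediate
17 | methyl 2-[1-hydroxy-5,7-dimethyl-3-vinyl-octahydro-1H-inden-2-yl]acetate; trans-fused, hydroxyl anti to the acetate arm, arm trans to vinyl | C=C[C@H]2[C@@H]3C[C@H](C)C[C@H](C)[C@H]3[C@@H](O)[C@@H]2CC(=O)OC | intermediate
18 | 1,4-diiodobenzene | Ic1ccc(I)cc1 | starting material
19 | (S)-epichlorohydrin | ClC[C@@H]1CO1 | starting material
20 | 4-iodophenylmagnesium chloride | Cl[Mg]c1ccc(I)cc1 | intermediate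
21 | (S)-1-chloro-3-(4-iodophenyl)propan-2-ol | Ic1ccc(C[C@@H](CCl)O)cc1 | intermediate
22 | (S)-tert-butyl{[1-chloro-3-(4-iodophenyl)propan-2-yl]oxy}dimethylsilane | Ic1ccc(C[C@@H](CCl)O[Si](C)(C)C(C)(C)C)cc1 | intermediate
23 | arylmagnesium chloride from 22 | Cl[Mg]c1ccc(C[C@@H](CCl)O[Si](C)(C)C(C)(C)C)cc1 | intermediate
24 | dimethyl arylboronate from 23 | COB(OC)c1ccc(C[C@@H](CCl)O[Si](C)(C)C(C)(C)C)cc1 | intermediate
25 | 4-[(S)-2-(tert-butyldimethylsilyloxy)-3-chloropropyl]phenol | Oc1ccc(C[C@@H](CCl)O[Si](C)(C)C(C)(C)C)cc1 | intermediate
26 | aryl ether methyl ester: 17 with the C15 oxygen inverted and bound to the aryl group of 25 | C=C[C@H]2[C@@H]3C[C@H](C)C[C@H](C)[C@H]3[C@H](Oc4ccc(C[C@@H](CCl)O[Si](C)(C)C(C)(C)C)cc4)[C@@H]2CC(=O)OC | intermediate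
27 | carboxylic acid of 26 | C=C[C@H]2[C@@H]3C[C@H](C)C[C@H](C)[C@H]3[C@H](Oc4ccc(C[C@@H](CCl)O[Si](C)(C)C(C)(C)C)cc4)[C@@H]2CC(=O)O | intermediate
28 | (E)-penta-2,4-dienoic acid | C=C/C=C/C(=O)O | starting material
29 | (E)-penta-2,4-dien-1-ol | C=C/C=C/CO | intermediate
30 | (E)-penta-2,4-dienyl ester of 27 | C=C[C@H]2[C@@H]3C[C@H](C)C[C@H](C)[C@H]3[C@H](Oc4ccc(C[C@@H](CCl)O[Si](C)(C)C(C)(C)C)cc4)[C@@H]2CC(=O)OC/C=C/C=C | intermediate
31 | trimethylsilyl ketene acetal of 30 (C33=C31 geometry not defined) | C=C[C@H]2[C@@H]3C[C@H](C)C[C@H](C)[C@H]3[C@H](Oc4ccc(C[C@@H](CCl)O[Si](C)(C)C(C)(C)C)cc4)[C@@H]2C=C(O[Si](C)(C)C)OC/C=C/C=C | intermediate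
32 | trimethylsilyl ester of 33 | C=C[C@H]2[C@@H]3C[C@H](C)C[C@H](C)[C@H]3[C@H](Oc4ccc(C[C@@H](CCl)O[Si](C)(C)C(C)(C)C)cc4)[C@@H]2[C@H](C(C=C)C=C)C(=O)O[Si](C)(C)C | intermediate
33 | acid with a penta-1,4-dien-3-yl group on C33 (C33 as in the target) | C=C[C@H]2[C@@H]3C[C@H](C)C[C@H](C)[C@H]3[C@H](Oc4ccc(C[C@@H](CCl)O[Si](C)(C)C(C)(C)C)cc4)[C@@H]2[C@H](C(C=C)C=C)C(=O)O | intermediate
34 | tricyclic acid: rings A, B and C complete, C3 vinyl trans to the C33 carboxyl | C=C[C@@H]1C=C[C@H]2[C@@H]3C[C@H](C)C[C@H](C)[C@H]3[C@H](Oc4ccc(C[C@@H](CCl)O[Si](C)(C)C(C)(C)C)cc4)[C@@H]2[C@H]1C(=O)O | intermediate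
35 | acyl imidazolide of 34 | C=C[C@@H]1C=C[C@H]2[C@@H]3C[C@H](C)C[C@H](C)[C@H]3[C@H](Oc4ccc(C[C@@H](CCl)O[Si](C)(C)C(C)(C)C)cc4)[C@@H]2[C@H]1C(=O)n1ccnc1 | intermediate
36 | β-keto methyl ester (C31 ketone, C27 methylene, C28 ester) with the silyl-protected side chain | C=C[C@@H]1C=C[C@H]2[C@@H]3C[C@H](C)C[C@H](C)[C@H]3[C@H](Oc4ccc(C[C@@H](CCl)O[Si](C)(C)C(C)(C)C)cc4)[C@@H]2[C@H]1C(=O)CC(=O)OC | intermediate
37 | β-keto ester with free chlorohydrin side chain | C=C[C@@H]1C=C[C@H]2[C@@H]3C[C@H](C)C[C@H](C)[C@H]3[C@H](Oc4ccc(C[C@@H](CCl)O)cc4)[C@@H]2[C@H]1C(=O)CC(=O)OC | intermediate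
38 | β-keto ester with 3-chloro-2-oxopropyl side chain | C=C[C@@H]1C=C[C@H]2[C@@H]3C[C@H](C)C[C@H](C)[C@H]3[C@H](Oc4ccc(CC(=O)CCl)cc4)[C@@H]2[C@H]1C(=O)CC(=O)OC | intermediate
39 | macrocyclic diketo ester (13-membered para-cyclophane; C24 and C31 ketones, methoxycarbonyl on C27; C27 epimers and enol forms interconvert) | C=C[C@@H]1C=C[C@H]2[C@@H]3C[C@H](C)C[C@H](C)[C@H]3[C@@H]3Oc4ccc(cc4)CC(=O)CC(C(=O)OC)C(=O)[C@@H]1[C@H]23 | intermediate
40 | target | C=C[C@@H]1C=C[C@H]2[C@@H]3C[C@H](C)C[C@H](C)[C@H]3[C@@H]3Oc4ccc(cc4)C[C@@]4(O)C[C@H](C(=O)N4)C(=O)[C@@H]1[C@H]23 | target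

## Step count and risks

Total: 27 steps. Longest linear sequence: 23 steps (steps 1–13, 17, 18 and 20–27); steps 14–16 and 19 make the two side fragments.

Step 13 (key step). The ketyl may be reduced further to the primary alcohol or couple to a pinacol before it reaches C34, or the anti preference may erode if the samarium alkoxide does not keep the pseudo-axial position. Fallback: from 16, a triazolium-derived N-heterocyclic carbene (intramolecular Stetter reaction) would add the C15 acyl anion equivalent to C34 and give the trans-fused hydrindanone keto ester F1, in which C34 is α to the ketone and settles trans to the C6 vinyl group. Reduction of F1 with NaBH4 at −40 °C should then give mainly the anti alcohol, because small hydrides enter 2-substituted cyclopentanones mostly cis to the substituent and the other face is also screened by the vinyl group. Any syn alcohol closes to a lactone and is removed. The route is rejoined at 17.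

Step 17. Substitution at C15 may be slow, because the incoming phenoxide must pass between the C33 arm and the C12 methyl, and anti elimination toward C14 may take over. Fallback: from 17, LiOH hydrolysis gives the hydroxy acid F2, and PPh3/DIAD then closes the cis-fused γ-lactone F3; here the inversion at C15 is done by the carboxylate arm, which already sits on the rear face of the carbinol. F3 has the natural C15 configuration. It is opened with KOH to the potassium hydroxy carboxylate and, without acidification, coupled with aryl iodide 22 (CuI, 3,4,7,8-tetramethyl-1,10-phenanthroline, Cs2CO3, PhMe, 90 °C; Ullmann-type O-arylation with retention). Acidification gives 27, where the route is rejoined.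

Step 26. Oligomerization, O-alkylation of the enolate or attack at the ketone may outrun the C-alkylation, because the 13-membered cyclophane is strained and the rigid ring C holds the C31 arm in one orientation. Fallback: from 33, the macrocycle is closed before ring C. Masamune homologation of 33 gives β-keto ester F4, HF·pyridine gives chlorohydrin F5, and DMP gives chloro ketone F6. Alkylation with Cs2CO3 in dilute MeCN, with the C33 arm still free to rotate, gives macrocycle F7, and the second-generation Grubbs catalyst then closes ring C across the macrocycle to give 39.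

Step 27. Ammonia may condense with the ketones (enaminone or pyrrole formation from the 1,4-diketone) faster than it aminolyses the ester, or the β-keto ester may cleave by retro-Claisen reaction at 110 °C. Fallback: the amide is made before the ring. From 34, Meldrum's acid with EDC and DMAP gives acyl Meldrum's acid F8, and heating with NH3 in 1,4-dioxane (capture of the acylketene) gives primary β-keto amide F9. HF·pyridine gives chlorohydrin F10 and DMP gives chloro ketone F11. Macro-alkylation with Cs2CO3 in dilute MeCN then forms C26–C27, and the amide nitrogen closes onto C24 at room temperature to give 40.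

## Further compounds

F1 | step 13 | methyl 2-[5,7-dimethyl-1-oxo-3-vinyl-octahydro-1H-inden-2-yl]acetate (trans-fused; arm trans to vinyl) | C=C[C@H]2[C@@H]3C[C@H](C)C[C@H](C)[C@H]3C(=O)[C@@H]2CC(=O)OC
F2 | step 17 | hydroxy acid of 17 | C=C[C@H]2[C@@H]3C[C@H](C)C[C@H](C)[C@H]3[C@@H](O)[C@@H]2CC(=O)O
F3 | step 17 | cis-fused γ-lactone between the C15 oxygen (inverted) and C31 | C=C[C@H]2[C@@H]3C[C@H](C)C[C@H](C)[C@H]3[C@@H]4OC(=O)C[C@H]24
F4 | step 26 | β-keto methyl ester from 33 (ring C open; silyl ether) | C=C[C@H]2[C@@H]3C[C@H](C)C[C@H](C)[C@H]3[C@H](Oc4ccc(C[C@@H](CCl)O[Si](C)(C)C(C)(C)C)cc4)[C@@H]2[C@H](C(C=C)C=C)C(=O)CC(=O)OC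
F5 | step 26 | chlorohydrin from F4 | C=C[C@H]2[C@@H]3C[C@H](C)C[C@H](C)[C@H]3[C@H](Oc4ccc(C[C@@H](CCl)O)cc4)[C@@H]2[C@H](C(C=C)C=C)C(=O)CC(=O)OC
F6 | step 26 | chloromethyl ketone from F5 | C=C[C@H]2[C@@H]3C[C@H](C)C[C@H](C)[C@H]3[C@H](Oc4ccc(CC(=O)CCl)cc4)[C@@H]2[C@H](C(C=C)C=C)C(=O)CC(=O)OC
F7 | step 26 | macrocyclic diketo ester with ring C still open (three vinyl groups) | C=C[C@H]2[C@@H]3C[C@H](C)C[C@H](C)[C@H]3[C@@H]4Oc5ccc(cc5)CC(=O)CC(C(=O)OC)C(=O)[C@@H](C(C=C)C=C)[C@H]24
F8 | step 27 | acyl Meldrum's acid from 34 (enol form) | C=C[C@@H]1C=C[C@H]2[C@@H]3C[C@H](C)C[C@H](C)[C@H]3[C@H](Oc4ccc(C[C@@H](CCl)O[Si](C)(C)C(C)(C)C)cc4)[C@@H]2[C@H]1C(O)=C1C(=O)OC(C)(C)OC1=O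
F9 | step 27 | primary β-keto amide (silyl ether) | C=C[C@@H]1C=C[C@H]2[C@@H]3C[C@H](C)C[C@H](C)[C@H]3[C@H](Oc4ccc(C[C@@H](CCl)O[Si](C)(C)C(C)(C)C)cc4)[C@@H]2[C@H]1C(=O)CC(N)=O
F10 | step 27 | β-keto amide chlorohydrin | C=C[C@@H]1C=C[C@H]2[C@@H]3C[C@H](C)C[C@H](C)[C@H]3[C@H](Oc4ccc(C[C@@H](CCl)O)cc4)[C@@H]2[C@H]1C(=O)CC(N)=O
F11 | step 27 | β-keto amide chloromethyl ketone | C=C[C@@H]1C=C[C@H]2[C@@H]3C[C@H](C)C[C@H](C)[C@H]3[C@H](Oc4ccc(CC(=O)CCl)cc4)[C@@H]2[C@H]1C(=O)CC(N)=O
A1 | alternative 1 | ring C tetraene with (E)-3-methylbuta-1,3-dienyl on C6 and a silyloxy (E)-enoate chain on C34 | C=C[C@@H]1C=C[C@@H](/C=C/C(C)=C)[C@H]([C@@H](O[Si](C)(C)C(C)(C)C)/C=C/C(=O)OC)[C@H]1CO[Si](C)(C)C(C)(C)C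
A2 | alternative 1 | tricyclic C8=C9 alkene with methoxycarbonyl on C12 | C=C[C@@H]1C=C[C@H]2[C@@H]3C=C(C)C[C@H](C(=O)OC)[C@H]3[C@H](O[Si](C)(C)C(C)(C)C)[C@@H]2[C@H]1CO[Si](C)(C)C(C)(C)C
A3 | alternative 2 | 14-membered α-chloro sulfone (sulfur between C23 and C24; chlorine on C24, configuration not defined) | C=C[C@@H]1C=C[C@H]2[C@@H]3C[C@H](C)C[C@H](C)[C@H]3[C@@H]3Oc4ccc(cc4)CS(=O)(=O)C(Cl)C[C@H](C(=O)OC)C(=O)[C@@H]1[C@H]23
A4 | alternative 2 | 13-membered (Z)-styrene β-keto ester | C=C[C@@H]1C=C[C@H]2[C@@H]3C[C@H](C)C[C@H](C)[C@H]3[C@@H]3Oc4ccc(cc4)/C=C\C[C@H](C(=O)OC)C(=O)[C@@H]1[C@H]23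
A5 | alternative 3 | triene methyl ester with two vinyl groups on C3 and one on C6 | C=C[C@H]2[C@@H]3C[C@H](C)C[C@H](C)[C@H]3[C@H](Oc4ccc(CCO[Si](C)(C)C(C)(C)C)cc4)[C@@H]2[C@H](C(C=C)C=C)C(=O)OC
A6 | alternative 3 | tricyclic C31 methyl ester | C=C[C@@H]1C=C[C@H]2[C@@H]3C[C@H](C)C[C@H](C)[C@H]3[C@H](Oc4ccc(CCO[Si](C)(C)C(C)(C)C)cc4)[C@@H]2[C@H]1C(=O)OC
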